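**Retrosynthetic overview**
1. The exocyclic C3=CH–Ar bond is cut first: aldol condensation of the (R)-butanolide 5 with vanillin acetate 6, E-alkene by E1cB elimination, phenol unmasked in the same pot.
2. Lactone 5 is cut at C4–C5 and at the acyl C–O bond: the β-carbon of enal 3, made nucleophilic as a carbene-bound homoenolate, attacks the carbonyl carbon of formaldehyde, and the new alkoxide closes the ring. This step sets C4.
3. Enal 3 comes from methyl eugenol 1 and crotonaldehyde 2 by cross-metathesis.
4. Ring order: both benzene rings are bought; the butanolide is the only ring made (step 2); the arylidene is attached afterwards (step 3).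

Assumption: the (5aS,10bR) triazolium salt is taken to give the R lactone; if it gives S, its commercially available (5aR,10bS) enantiomer is used and nothing else changes.

**Route**

Step 1
Reactants: 1 methyl eugenol (4-allyl-1,2-dimethoxybenzene); 2 (E)-crotonaldehyde
Product: 3 (E)-4-(3,4-dimethoxyphenyl)but-2-enal
Conditions: 2 (4 equiv), [1,3-bis(2,4,6-trimethylphenyl)imidazolidin-2-ylidene]dichloro(2-isopropoxybenzylidene)ruthenium (second-generation Hoveyda–Grubbs catalyst, 2 mol%), 1,4-benzoquinone (10 mol%), CH2Cl2, 40 °C, 12 h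
Reagents that add atoms: none
Why: Olefin cross-metathesis of a terminal allylarene with an electron-poor enal used in excess is selective for the cross product, loses propene, and gives the conjugated E-alkene as the thermodynamic isomer; benzoquinone suppresses allyl-to-propenyl migration.

Step 2
Reactants: 3 (E)-4-(3,4-dimethoxyphenyl)but-2-enal; 4 paraformaldehyde
Product: 5 (R)-4-(3,4-dimethoxybenzyl)dihydrofuran-2(3H)-one
Conditions: 4 (3 equiv CH2O), (5aS,10bR)-2-mesityl-5a,10b-dihydro-4H,6H-indeno[2,1-b][1,2,4]triazolo[4,3-d][1,4]oxazin-2-ium chloride (10 mol%), iPr2NEt (20 mol%), 4 Å MS, THF, 40 °C, 24 h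
Reagents that add atoms: none
Why: Proposed new method: the triazolylidene adds to the enal to give a catalyst-bound homoenolate whose β-carbon (normally electrophilic) attacks formaldehyde released slowly from the polymer, then tautomerisation to the acyl azolium and O-acylation by the new alkoxide close the lactone and free the carbene, with the indane-fused N-mesityl catalyst shielding one face of the β-carbon so that C4 is set as R by catalyst control; the closest known reactions are the carbene-catalysed homoenolate [3+2] annulation of enals with aryl aldehydes and activated ketones, the carbene-catalysed hydroxymethylation of aldehydes with paraformaldehyde, and catalyst-controlled enantioselective homoenolate additions to nitroalkenes.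

Step 3
Reactants: 5 (R)-4-(3,4-dimethoxybenzyl)dihydrofuran-2(3H)-one; 6 vanillin acetate (4-formyl-2-methoxyphenyl acetate)
Product: 10 (3E,4R)-3-(4-hydroxy-3-methoxybenzylidene)-4-(3,4-dimethoxybenzyl)dihydrofuran-2(3H)-one, via lithium aldolate 7 (not isolated), via aldol acetate 8 (not isolated), via arylidene lactone aryl acetate 9 (not isolated)
Conditions: LiN(SiMe3)2 (1.1 equiv), THF, −78 °C; 6 (1.2 equiv), −78 °C, 1 h; Ac2O (3 equiv), −78 to 0 °C; DBU (5 equiv), 23 °C, 6 h; MeOH, 23 °C, 1 h; aq. NH4Cl
Reagents that add atoms: none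
Why: Telescoped aldol condensation: the lactone lithium enolate adds to the aldehyde anti to the C4 benzyl group, the aldolate is O-acetylated, DBU effects E1cB elimination to the thermodynamically preferred E-arylidene (aryl anti to the lactone carbonyl), and DBU-catalysed methanolysis removes the phenyl acetate; C4 is not alpha to the carbonyl and is untouched, and the two transient stereocentres vanish in the elimination.

**Compound list**
1 | methyl eugenol (4-allyl-1,2-dimethoxybenzene) | C=CCc1ccc(OC)c(OC)c1 | starting material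
2 | (E)-crotonaldehyde | C/C=C/C=O | starting material
3 | (E)-4-(3,4-dimethoxyphenyl)but-2-enal | O=C/C=C/Cc1ccc(OC)c(OC)c1 | intermediate
4 | paraformaldehyde, HO(CH2O)nH, drawn as the octamer | OCOCOCOCOCOCOCOCO | starting material
5 | (R)-4-(3,4-dimethoxybenzyl)dihydrofuran-2(3H)-one | O=C1OC[C@@H](C1)Cc2ccc(OC)c(OC)c2 | intermediate
6 | vanillin acetate (4-formyl-2-methoxyphenyl acetate) | CC(=O)Oc1ccc(C=O)cc1OC | starting material
7 | lithium alkoxide of (3S,4R)-3-[(4-acetoxy-3-methoxyphenyl)(hydroxy)methyl]-4-(3,4-dimethoxybenzyl)dihydrofuran-2(3H)-one (3,4-trans, both carbinol epimers) | [Li+].[O-]C(c1ccc(OC(C)=O)c(OC)c1)[C@H]1C(=O)OC[C@@H]1Cc1ccc(OC)c(OC)c1 | intermediate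
8 | (4-acetoxy-3-methoxyphenyl)[(3S,4R)-4-(3,4-dimethoxybenzyl)-2-oxotetrahydrofuran-3-yl]methyl acetate (both carbinol epimers) | CC(=O)OC(c1ccc(OC(C)=O)c(OC)c1)[C@H]1C(=O)OC[C@@H]1Cc1ccc(OC)c(OC)c1 | intermediate
9 | 4-{(E)-[(4R)-4-(3,4-dimethoxybenzyl)-2-oxodihydrofuran-3(2H)-ylidene]methyl}-2-methoxyphenyl acetate | CC(=O)Oc1ccc(/C=C2/C(=O)OC[C@@H]2Cc2ccc(OC)c(OC)c2)cc1OC | intermediate
10 | (3E,4R)-3-(4-hydroxy-3-methoxybenzylidene)-4-(3,4-dimethoxybenzyl)dihydrofuran-2(3H)-one | COc1cc(/C=C2/C(=O)OC[C@@H]2Cc2ccc(OC)c(OC)c2)ccc1O | target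

**Count and risks**
Total steps: 3. Longest linear sequence: 3 (1 → 3 → 5 → 10).

Most likely to fail, in order:

Step 2. The carbene may instead consume formaldehyde by self-condensation or transfer it as an acyl anion, the enal may dimerise or be deprotonated at its benzylic γ-position, and enantiocontrol with so small an electrophile is untested. The fallback sets out from 3 and comes back at 5; it brings in the same carbon as a nitronate under iminium catalysis. Enal 3, CH3NO2 and (S)-2-[diphenyl(trimethylsilyloxy)methyl]pyrrolidine (10 mol%, PhCO2H, MeOH, 23 °C; addition anti to the bulky group) give (R)-3-(3,4-dimethoxybenzyl)-4-nitrobutanal F2. Pinnick oxidation (NaClO2, NaH2PO4, 2-methyl-2-butene, tBuOH/H2O) gives (R)-3-(3,4-dimethoxybenzyl)-4-nitrobutanoic acid F3, and MeOH with catalytic H2SO4 gives methyl (R)-3-(3,4-dimethoxybenzyl)-4-nitrobutanoate F4. NaNO2/AcOH in DMSO at 35 °C turns the primary nitro group into the acid, (R)-2-(3,4-dimethoxybenzyl)-4-methoxy-4-oxobutanoic acid F5, without passing through an epimerisable aldehyde. BH3·SMe2 reduces only the free acid to methyl (R)-3-(3,4-dimethoxybenzyl)-4-hydroxybutanoate F6, which lactonises with catalytic TsOH to 5.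

Step 3. The enolate may attack the aryl acetate of 6 instead of the aldehyde, elimination may be incomplete, or E/Z mixtures may form. The fallback sets out from 5 and comes back at 9; it forms the alkene by phosphonate olefination. Lactone 5 with LiN(iPr)2 (2.2 equiv) and ClP(O)(OEt)2 in THF at −78 °C gives the enol phosphate diethyl (R)-4-(3,4-dimethoxybenzyl)-4,5-dihydrofuran-2-yl phosphate F7. The second equivalent of amide rearranges it by a 1,3 O-to-C phosphoryl shift to diethyl [(3R,4S)-4-(3,4-dimethoxybenzyl)-2-oxotetrahydrofuran-3-yl]phosphonate F8. Horner–Wadsworth–Emmons reaction of F8 with 6 (LiCl, DBU, MeCN, 23 °C) gives 9, which MeOH/DBU deacetylates to 10 as in the last stage of step 3.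

Step 1. Ruthenium hydride species may move the allyl double bond of 1 into conjugation, giving a styrene and a shorter enal, or isomerise 3. The fallback sets out from 1 and comes back at 3. Oxidative cleavage of 1 (K2OsO4·2H2O cat., NaIO4, 2,6-lutidine, dioxane/H2O) gives (3,4-dimethoxyphenyl)acetaldehyde F1. Wittig olefination of F1 with (triphenylphosphoranylidene)acetaldehyde (toluene, 60 °C) gives 3.

**Further compounds**
F1 | step 1 | (3,4-dimethoxyphenyl)acetaldehyde | O=CCc1ccc(OC)c(OC)c1
F2 | step 2 | (R)-3-(3,4-dimethoxybenzyl)-4-nitrobutanal | [O-][N+](=O)C[C@@H](CC=O)Cc1ccc(OC)c(OC)c1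
F3 | step 2 | (R)-3-(3,4-dimethoxybenzyl)-4-nitrobutanoic acid | [O-][N+](=O)C[C@@H](CC(=O)O)Cc1ccc(OC)c(OC)c1
F4 | step 2 | methyl (R)-3-(3,4-dimethoxybenzyl)-4-nitrobutanoate | [O-][N+](=O)C[C@@H](CC(=O)OC)Cc1ccc(OC)c(OC)c1
F5 | step 2 | (R)-2-(3,4-dimethoxybenzyl)-4-methoxy-4-oxobutanoic acid | OC(=O)[C@@H](CC(=O)OC)Cc1ccc(OC)c(OC)c1
F6 | step 2 | methyl (R)-3-(3,4-dimethoxybenzyl)-4-hydroxybutanoate | OC[C@@H](CC(=O)OC)Cc1ccc(OC)c(OC)c1
F7 | step 3 | diethyl (R)-4-(3,4-dimethoxybenzyl)-4,5-dihydrofuran-2-yl phosphate | CCOP(=O)(OCC)OC1=C[C@@H](Cc2ccc(OC)c(OC)c2)CO1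
F8 | step 3 | diethyl [(3R,4S)-4-(3,4-dimethoxybenzyl)-2-oxotetrahydrofuran-3-yl]phosphonate | CCOP(=O)(OCC)[C@H]1C(=O)OC[C@@H]1Cc1ccc(OC)c(OC)c1
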